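**Retrosynthetic overview**

1. Carbocycle numbering used here: C1 = CH bearing the aroyl group, C2 = CH2, C3 = CH=, C4 = =C(4-methylpent-3-enyl), C5 = CH2, C6 = CHPh. Target 22 comes from bis-MOM ether 21 by acetal cleavage; 21 comes from enone 18 by rhodium-catalysed asymmetric 1,4-addition of PhB(OH)2 (C6–Ph bond, C6 stereocentre) and base equilibration at C1.
2. Key disconnection: ring bonds C2–C3 and C4–C5 together, by a cobalt-catalysed [4+2] of alkyne 15 (C3≡C4) with the 2-substituted buta-1,3-diene 13 (C5=C6–C1=C2), which already carries the whole arene as a silyl-protected carbinol on C1.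
3. Enabling feature: the only ring alkene, C3=C4, lies between two ring CH2 groups (C2 and C5), so the ring is an alkyne set between the termini of a diene. The C1=C6 bond left in the cyclohexa-1,4-diene is conjugated with the aryl ketone on C1, which is where phenyl and hydrogen must be added.
4. Diene 13 comes from the hexasubstituted benzaldehyde 9 by indium-mediated buta-1,3-dien-2-ylation. Aldehyde 9 comes from 5-methoxybenzene-1,3-diol by bis-MOM protection and three regiocontrolled metalations (CH3, CO2Me, CHO).
5. Ring order: the benzene ring is bought and substituted; the carbocycle is the only ring formed (step 9).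

Key step: step 9

Remark on the chemistry: the carbinol carbon in 11, 12, 13, 16 and 17 is formed racemic and is erased by the oxidation in step 11, so it is drawn without configuration.

**Route**

Step 1
Reactants: 1 5-methoxybenzene-1,3-diol
Product: 2 bis-MOM ether 1-methoxy-3,5-bis(methoxymethoxy)benzene
Conditions: NaH (2.5 equiv), MOMCl (2.4 equiv), DMF, 0 °C → rt
Reagents that add atoms: chloromethyl methyl ether, COCCl
Why: Williamson-type O-alkylation of both phenoxides gives the two acetal ethers that later serve as metalation-directing groups; no stereocentre is involved.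

Step 2
Reactants: 2 bis-MOM ether 1-methoxy-3,5-bis(methoxymethoxy)benzene
Product: 4 arene 5-methoxy-1,3-bis(methoxymethoxy)-2-methylbenzene, via aryllithium 3 (not isolated)
Conditions: n-BuLi (1.1 equiv), THF, 0 °C, 1 h; then MeI, 0 °C → rt
Reagents that add atoms: iodomethane, CI
Why: Directed ortho-metalation should occur at the ring position between the two OMOM groups, which is doubly chelated by the stronger of the two directing groups (OMOM over OMe), and the aryllithium is then methylated by SN2 on iodomethane.

Step 3
Reactants: 4 arene 5-methoxy-1,3-bis(methoxymethoxy)-2-methylbenzene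
Product: 6 methyl 6-methoxy-2,4-bis(methoxymethoxy)-3-methylbenzoate, via aryllithium 5 (not isolated)
Conditions: n-BuLi (1.1 equiv), TMEDA, THF, 0 °C; then cannulated into ClCO2Me (3 equiv), THF, −78 °C
Reagents that add atoms: methyl chloroformate, COC(=O)Cl
Why: A second directed ortho-metalation takes one of the two equivalent positions flanked by OMOM and OMe, and inverse addition of the aryllithium to excess chloroformate gives the ester without double addition because the doubly ortho-substituted ester is hindered.

Step 4
Reactants: 6 methyl 6-methoxy-2,4-bis(methoxymethoxy)-3-methylbenzoate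
Product: 7 methyl 3-iodo-2-methoxy-4,6-bis(methoxymethoxy)-5-methylbenzoate
Conditions: NIS (1.1 equiv), MeCN, 0 °C → rt, dark
Reagents that add atoms: N-iodosuccinimide, O=C1CCC(=O)N1I
Why: Electrophilic aromatic iodination can only take the last ring C–H, which is activated by three alkoxy groups, and neutral NIS spares the acid-labile MOM acetals.

Step 5
Reactants: 7 methyl 3-iodo-2-methoxy-4,6-bis(methoxymethoxy)-5-methylbenzoate
Product: 9 methyl 3-formyl-2-methoxy-4,6-bis(methoxymethoxy)-5-methylbenzoate, via arylmagnesium chloride 8 (not isolated)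
Conditions: iPrMgCl·LiCl (1.1 equiv), THF, −40 °C; then DMF (3 equiv), −40 °C → rt; aq NH4Cl
Reagents that add atoms: N,N-dimethylformamide, CN(C)C=O
Why: Iodine–magnesium exchange with the turbo-Grignard reagent is faster than attack on the hindered methyl ester, and the arylmagnesium is formylated by DMF (Bouveault aldehyde synthesis).

Step 6
Reactants: 9 methyl 3-formyl-2-methoxy-4,6-bis(methoxymethoxy)-5-methylbenzoate; 10 dibromide 1,4-dibromobut-2-yne
Product: 12 methyl 3-(1-hydroxy-2-methylidenebut-3-en-1-yl)-2-methoxy-4,6-bis(methoxymethoxy)-5-methylbenzoate (racemic), via bromoallene carbinol 11 (not isolated)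
Conditions: In powder (2.5 equiv), THF/H2O (1:1), rt
Reagents that add atoms: none
Why: Barbier-type indium-mediated buta-1,3-dien-2-ylation in water, in which the propargylic organoindium from 10 adds to the aldehyde with allylic transposition (SE2') to give bromoallene 11, whose C–Br bond is reduced by further indium and protonated with transposition to the 2-substituted diene; the ester is inert and the new carbinol centre is racemic and erased in step 11.

Step 7
Reactants: 12 methyl 3-(1-hydroxy-2-methylidenebut-3-en-1-yl)-2-methoxy-4,6-bis(methoxymethoxy)-5-methylbenzoate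
Product: 13 methyl 2-methoxy-4,6-bis(methoxymethoxy)-5-methyl-3-{2-methylidene-1-[(triethylsilyl)oxy]but-3-en-1-yl}benzoate
Conditions: TESCl (1.3 equiv), imidazole (2.5 equiv), DMF, rt
Reagents that add atoms: chlorotriethylsilane, CC[Si](Cl)(CC)CC
Why: Imidazole-promoted silylation with the small triethylsilyl group should proceed on the hindered secondary alcohol and masks the ionisable benzylic, allylic hydroxyl before exposure to zinc halides.

Step 8
Reactants: 14 homoprenyl bromide 5-bromo-2-methylpent-2-ene
Product: 15 enyne 6-methylhept-5-en-1-yne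
Conditions: LiC≡CH·H2NCH2CH2NH2 (1.5 equiv), DMSO, 10 °C → rt
Reagents that add atoms: lithium acetylide (ethylenediamine complex), [Li]C#C.NCCN
Why: SN2 alkylation of lithium acetylide by a primary bromide in DMSO is a standard terminal-alkyne synthesis and leaves the trisubstituted alkene untouched.

Step 9
Reactants: 13 methyl 2-methoxy-4,6-bis(methoxymethoxy)-5-methyl-3-{2-methylidene-1-[(triethylsilyl)oxy]but-3-en-1-yl}benzoate; 15 enyne 6-methylhept-5-en-1-yne
Product: 16 methyl 2-methoxy-4,6-bis(methoxymethoxy)-5-methyl-3-{[4-(4-methylpent-3-en-1-yl)cyclohexa-1,4-dien-1-yl][(triethylsilyl)oxy]methyl}benzoate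
Conditions: CoBr2(dppe) (10 mol%), Zn powder (20 mol%), ZnI2 (20 mol%), CH2Cl2, rt, argon, 15 (1.5 equiv) added over 2 h
Reagents that add atoms: none
Why: Zinc reduces CoBr2(dppe) to a cationic monovalent cobalt–dppe species (ZnI2 abstracts bromide) that binds the s-cis diene of 13 and the terminal alkyne of 15, couples them oxidatively to a trivalent cobaltacycle (σ-vinyl, η3-allyl) and closes the ring by reductive elimination. The closest known reaction type is the cobalt-catalysed neutral Diels–Alder reaction ([4+2] cycloaddition) of unactivated terminal alkynes with 2-substituted buta-1,3-dienes to give cyclohexa-1,4-dienes, a union that the thermal reaction of this electronically unmatched pair would not deliver. The six-membered carbocycle is closed in an intermolecular [4+2] mode, the two CH2 termini of the diene bonding to the two alkyne carbons. No stereocentre is created; the silyloxy carbon stays racemic and is erased in step 11. The step needs regioselectivity for the 1,4-disubstituted ("para") ring and chemoselectivity over alkyne cyclotrimerisation and over the trisubstituted alkene; the dppe ligand and the bulky 2-substituent of the diene should keep the alkyne substituent remote from the diene substituent, slow addition of 15 should suppress trimerisation, and trisubstituted alkenes do not engage this catalyst. The benzylic oxygen is carried as a silyl ether so that the Lewis-acidic zinc salts do not ionise it.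

Step 10
Reactants: 16 methyl 2-methoxy-4,6-bis(methoxymethoxy)-5-methyl-3-{[4-(4-methylpent-3-en-1-yl)cyclohexa-1,4-dien-1-yl][(triethylsilyl)oxy]methyl}benzoate
Product: 17 methyl 3-{hydroxy[4-(4-methylpent-3-en-1-yl)cyclohexa-1,4-dien-1-yl]methyl}-2-methoxy-4,6-bis(methoxymethoxy)-5-methylbenzoate
Conditions: TBAF (1.2 equiv), THF, 0 °C
Reagents that add atoms: none
Why: Fluoride-mediated desilylation cleaves the Si–O bond selectively, and the MOM acetals, the ester and the skipped diene are inert to it at 0 °C.

Step 11
Reactants: 17 methyl 3-{hydroxy[4-(4-methylpent-3-en-1-yl)cyclohexa-1,4-dien-1-yl]methyl}-2-methoxy-4,6-bis(methoxymethoxy)-5-methylbenzoate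
Product: 18 methyl 2-methoxy-4,6-bis(methoxymethoxy)-5-methyl-3-{[4-(4-methylpent-3-en-1-yl)cyclohexa-1,4-dien-1-yl]carbonyl}benzoate
Conditions: Dess–Martin periodinane (1.3 equiv), CH2Cl2, 0 °C → rt
Reagents that add atoms: none
Why: Dess–Martin oxidation converts the benzylic, allylic alcohol into the enone under non-basic, non-dehydrogenating conditions that should neither aromatise nor isomerise the cyclohexa-1,4-diene, and it removes the racemic carbinol centre.

Step 12
Reactants: 18 methyl 2-methoxy-4,6-bis(methoxymethoxy)-5-methyl-3-{[4-(4-methylpent-3-en-1-yl)cyclohexa-1,4-dien-1-yl]carbonyl}benzoate; 19 phenylboronic acid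
Product: 21 methyl 2-methoxy-4,6-bis(methoxymethoxy)-5-methyl-3-{[(1R,6R)-4-(4-methylpent-3-en-1-yl)-6-phenylcyclohex-3-en-1-yl]carbonyl}benzoate, via cis-ketone 20 (not isolated)
Conditions: [Rh(OH)((S)-BINAP)]2 (2.5 mol%), PhB(OH)2 (3 equiv), dioxane/H2O (10:1), 50 °C; then NaOMe (0.3 equiv), MeOH, rt
Reagents that add atoms: none
Why: Hayashi–Miyaura rhodium-catalysed asymmetric 1,4-addition of an arylboronic acid to an enone, in which by the established facial model the (S)-BINAP–phenylrhodium species should insert the C1=C6 bond from its α-si face and so place phenyl on C6 with the R configuration, water protonates the enolate to C1 epimers (cis-ketone 20 expected as the kinetic one, by analogy with 1-nitrocyclohexene), and methoxide then equilibrates C1 through the enolate to the more stable trans (1R,6R) ketone while C6 cannot epimerise.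

Step 13
Reactants: 21 methyl 2-methoxy-4,6-bis(methoxymethoxy)-5-methyl-3-{[(1R,6R)-4-(4-methylpent-3-en-1-yl)-6-phenylcyclohex-3-en-1-yl]carbonyl}benzoate
Product: 22 methyl 2,4-dihydroxy-6-methoxy-3-methyl-5-{[(1R,6R)-4-(4-methylpent-3-en-1-yl)-6-phenylcyclohex-3-en-1-yl]carbonyl}benzoate
Conditions: HCl (2 M aq)/MeOH/THF, rt
Reagents that add atoms: none
Why: Acid-catalysed acetal cleavage removes both MOM groups, which are each ortho to a carbonyl and therefore labile at room temperature, while the isolated trisubstituted alkenes, the methyl ester and the stereocentres (C1 already at its thermodynamic configuration) should be unaffected.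

**Compound list**

1 | 5-methoxybenzene-1,3-diol | COc1cc(O)cc(O)c1 | starting material
2 | 1-methoxy-3,5-bis(methoxymethoxy)benzene | COCOc1cc(OC)cc(OCOC)c1 | intermediate
3 | [4-methoxy-2,6-bis(methoxymethoxy)phenyl]lithium (formed in the flask) | [Li]c1c(OCOC)cc(OC)cc1OCOC | intermediate
4 | 5-methoxy-1,3-bis(methoxymethoxy)-2-methylbenzene | COCOc1cc(OC)cc(OCOC)c1C | intermediate
5 | [6-methoxy-2,4-bis(methoxymethoxy)-3-methylphenyl]lithium (formed in the flask) | [Li]c1c(OC)cc(OCOC)c(C)c1OCOC | intermediate
6 | methyl 6-methoxy-2,4-bis(methoxymethoxy)-3-methylbenzoate | COC(=O)c1c(OCOC)c(C)c(OCOC)cc1OC | intermediate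
7 | methyl 3-iodo-2-methoxy-4,6-bis(methoxymethoxy)-5-methylbenzoate | COC(=O)c1c(OCOC)c(C)c(OCOC)c(I)c1OC | intermediate
8 | chloro[2-methoxy-3-(methoxycarbonyl)-4,6-bis(methoxymethoxy)-5-methylphenyl]magnesium (formed in the flask) | COC(=O)c1c(OCOC)c(C)c(OCOC)c([Mg]Cl)c1OC | intermediate
9 | methyl 3-formyl-2-methoxy-4,6-bis(methoxymethoxy)-5-methylbenzoate | COC(=O)c1c(OCOC)c(C)c(OCOC)c(C=O)c1OC | intermediate
10 | 1,4-dibromobut-2-yne | BrCC#CCBr | starting material
11 | methyl 3-[2-(bromomethyl)-1-hydroxybuta-2,3-dien-1-yl]-2-methoxy-4,6-bis(methoxymethoxy)-5-methylbenzoate (racemic, formed in the flask) | COC(=O)c1c(OCOC)c(C)c(OCOC)c(C(O)C(CBr)=C=C)c1OC | intermediate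
12 | methyl 3-(1-hydroxy-2-methylidenebut-3-en-1-yl)-2-methoxy-4,6-bis(methoxymethoxy)-5-methylbenzoate (racemic) | COC(=O)c1c(OCOC)c(C)c(OCOC)c(C(O)C(=C)C=C)c1OC | intermediate
13 | methyl 2-methoxy-4,6-bis(methoxymethoxy)-5-methyl-3-{2-methylidene-1-[(triethylsilyl)oxy]but-3-en-1-yl}benzoate (racemic) | COC(=O)c1c(OCOC)c(C)c(OCOC)c(C(O[Si](CC)(CC)CC)C(=C)C=C)c1OC | intermediate
14 | 5-bromo-2-methylpent-2-ene | CC(C)=CCCBr | starting material
15 | 6-methylhept-5-en-1-yne | C#CCCC=C(C)C | intermediate
16 | methyl 2-methoxy-4,6-bis(methoxymethoxy)-5-methyl-3-{[4-(4-methylpent-3-en-1-yl)cyclohexa-1,4-dien-1-yl][(triethylsilyl)oxy]methyl}benzoate (racemic) | COC(=O)c1c(OCOC)c(C)c(OCOC)c(C(O[Si](CC)(CC)CC)C2=CCC(CCC=C(C)C)=CC2)c1OC | intermediate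
17 | methyl 3-{hydroxy[4-(4-methylpent-3-en-1-yl)cyclohexa-1,4-dien-1-yl]methyl}-2-methoxy-4,6-bis(methoxymethoxy)-5-methylbenzoate (racemic) | COC(=O)c1c(OCOC)c(C)c(OCOC)c(C(O)C2=CCC(CCC=C(C)C)=CC2)c1OC | intermediate
18 | methyl 2-methoxy-4,6-bis(methoxymethoxy)-5-methyl-3-{[4-(4-methylpent-3-en-1-yl)cyclohexa-1,4-dien-1-yl]carbonyl}benzoate | COC(=O)c1c(OCOC)c(C)c(OCOC)c(C(=O)C2=CCC(CCC=C(C)C)=CC2)c1OC | intermediate
19 | phenylboronic acid | OB(O)c1ccccc1 | starting material
20 | methyl 2-methoxy-4,6-bis(methoxymethoxy)-5-methyl-3-{[(1S,6R)-4-(4-methylpent-3-en-1-yl)-6-phenylcyclohex-3-en-1-yl]carbonyl}benzoate (cis, formed in the flask) | COC(=O)c1c(OCOC)c(C)c(OCOC)c(C(=O)[C@H]2CC=C(CCC=C(C)C)C[C@H]2c2ccccc2)c1OC | intermediate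
21 | methyl 2-methoxy-4,6-bis(methoxymethoxy)-5-methyl-3-{[(1R,6R)-4-(4-methylpent-3-en-1-yl)-6-phenylcyclohex-3-en-1-yl]carbonyl}benzoate (trans) | COC(=O)c1c(OCOC)c(C)c(OCOC)c(C(=O)[C@@H]2CC=C(CCC=C(C)C)C[C@H]2c2ccccc2)c1OC | intermediate
22 | methyl 2,4-dihydroxy-6-methoxy-3-methyl-5-{[(1R,6R)-4-(4-methylpent-3-en-1-yl)-6-phenylcyclohex-3-en-1-yl]carbonyl}benzoate | COC(=O)c1c(O)c(C)c(O)c(C(=O)[C@@H]2CC=C(CCC=C(C)C)C[C@H]2c2ccccc2)c1OC | target

**Step count and risks**

Total step count: 13. Longest linear sequence: 12 steps (steps 1–7 and 9–13; step 8 is a one-step side branch).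

Steps most likely to fail:

Step 9 (key cycloaddition). What may go wrong: regiochemical leakage towards the 1,3-disubstituted cyclohexadiene, alkyne cyclotrimerisation outrunning the hindered diene, ionisation of the electron-rich benzylic silyl ether by the zinc halides, and dehydrogenation of the cyclohexa-1,4-diene to the arene on handling in air. Fallback, which builds the same cyclohexadiene by a thermal cycloaddition with reversed roles: setting out from aldehyde 9, addition of ethynylmagnesium bromide (THF, −78 °C) would give the ethynyl carbinol F1, and Dess–Martin oxidation would give the aryl ethynyl ketone F2. Heating F2 with commercial myrcene (toluene, 80–110 °C) in a thermal Diels–Alder reaction should give the 1,4-adduct, which is enone 18, after chromatographic removal of the 1,3-isomer. The route is rejoined at 18 and continues with step 12.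

Step 12 (asymmetric phenyl addition). What may go wrong: slow insertion into the α-substituted, hindered enone so that protodeboronation consumes the boronic acid, base- or rhodium-hydride-mediated migration of the skipped diene into conjugation or its aromatisation, and loss of facial selectivity because the aryl ketone is twisted. Fallback, a stoichiometric racemic addition followed by resolution: setting out from enone 18, Ph2CuLi (from PhLi and CuI) with TMSCl in THF at −78 °C should give the silyl enol ether F3. NaOMe in MeOH would cleave it and equilibrate C1 to the racemic trans ketone, that is 21 together with its (1S,6S) enantiomer F4. Preparative chromatography on a chiral stationary phase would deliver 21, where the route is rejoined.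

Step 6 (dienylation of the aldehyde). What may go wrong: sluggish addition to the doubly ortho-substituted aldehyde, delivery of homopropargyl or allenyl carbinols by the ambident organoindium, incomplete reduction of bromoallene 11, and cleavage of MOM ethers by acidic indium salts in water. Fallback, with a preformed allenylmethyl halide under anhydrous conditions: setting out from aldehyde 9, 4-bromobuta-1,2-diene F5 (from commercial buta-2,3-dien-1-ol with PBr3 and pyridine in Et2O) and CrCl2 (3 equiv, THF, rt) would react in a Nozaki–Hiyama addition. The buta-2,3-dienylchromium species adds through a cyclic transition state at its γ-carbon and can therefore only give the buta-1,3-dien-2-yl carbinol 12, where the route is rejoined.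

Further compounds
F1 | step 9 | methyl 3-(1-hydroxyprop-2-yn-1-yl)-2-methoxy-4,6-bis(methoxymethoxy)-5-methylbenzoate (racemic) | COC(=O)c1c(OCOC)c(C)c(OCOC)c(C(O)C#C)c1OC
F2 | step 9 | methyl 2-methoxy-4,6-bis(methoxymethoxy)-5-methyl-3-(prop-2-ynoyl)benzoate | COC(=O)c1c(OCOC)c(C)c(OCOC)c(C(=O)C#C)c1OC
F3 | step 12 | methyl 2-methoxy-4,6-bis(methoxymethoxy)-5-methyl-3-{[4-(4-methylpent-3-en-1-yl)-6-phenylcyclohex-3-en-1-ylidene][(trimethylsilyl)oxy]methyl}benzoate (racemic, enol ether geometry not defined) | COC(=O)c1c(OCOC)c(C)c(OCOC)c(C(O[Si](C)(C)C)=C2CC=C(CCC=C(C)C)CC2c2ccccc2)c1OC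
F4 | step 12 | methyl 2-methoxy-4,6-bis(methoxymethoxy)-5-methyl-3-{[(1S,6S)-4-(4-methylpent-3-en-1-yl)-6-phenylcyclohex-3-en-1-yl]carbonyl}benzoate | COC(=O)c1c(OCOC)c(C)c(OCOC)c(C(=O)[C@H]2CC=C(CCC=C(C)C)C[C@@H]2c2ccccc2)c1OC
F5 | step 6 | 4-bromobuta-1,2-diene | C=C=CCBr
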